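The flavonol is disconnected at the O1–C8a bond of ring C. In ring A the three oxygens (O1 on C8a, the C5 hydroxyl, the C7 hydroxyl) lie meta to one another and ortho or para to C4a, which carries the C4 carbonyl, so a 2,4,6-trifluorobenzoyl unit can serve as ring A with every fluorine as a masked oxygen. In the key step mild base converts the 2-(methoxymethoxy)-1,3-diketone 14, which links the finished ring B (chromene, prenyl, protected phenol) to the trifluoroarene, into flavone 15 by intramolecular SNAr in one operation. The remaining fluorines then become the C7 and C5 oxygens, and a Claisen shift delivers the C8 1,1-dimethylallyl group.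

Key step: step 8

Remark: the target has no stereocentre, and 11 and 14 are racemic with their sp3 centres erased in steps 6 and 8; the acid chloride 13 and the stannanes 7 and 9 are assumed to be purchasable.
Abbreviations: MOM = methoxymethyl; ArB = 8-(methoxymethoxy)-2,2-dimethyl-5-(3-methylbut-2-en-1-yl)-2H-chromen-6-yl (the complete ring B unit).

Step 1
Reactants: 1 2-bromo-4,5-dihydroxybenzaldehyde; 2 3-chloro-3-methylbut-1-yne
Product: 3 2-bromo-5-hydroxy-4-[(2-methylbut-3-yn-2-yl)oxy]benzaldehyde
Conditions: DBU (1.1 equiv), CuCl2·2H2O (1 mol %), MeCN, 0 °C → rt, argon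
Reagents that add atoms: none
Why: Copper-catalysed propargylic etherification with one equivalent of base should take place at the 4-hydroxyl, which is para to the formyl group and therefore the more acidic and first-deprotonated of the two phenols.

Step 2
Reactants: 3 2-bromo-5-hydroxy-4-[(2-methylbut-3-yn-2-yl)oxy]benzaldehyde
Product: 4 2-bromo-5-(methoxymethoxy)-4-[(2-methylbut-3-yn-2-yl)oxy]benzaldehyde
Conditions: MOMCl, i-Pr2NEt, CH2Cl2, 0 °C → rt
Reagents that add atoms: chloromethyl methyl ether, COCCl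
Why: O-Alkylation of the remaining phenol with the reactive chloromethyl ether under amine base (MOM ether formation) is routine and leaves aldehyde, bromide and alkyne untouched.

Step 3
Reactants: 4 2-bromo-5-(methoxymethoxy)-4-[(2-methylbut-3-yn-2-yl)oxy]benzaldehyde
Product: 6 5-bromo-8-(methoxymethoxy)-2,2-dimethyl-2H-chromene-6-carbaldehyde, via ortho-allenylphenol 5 (not isolated)
Conditions: PhNEt2, 185 °C, argon
Reagents that add atoms: none
Why: Aromatic propargyl Claisen rearrangement to the only free ortho carbon (C3, since C5 carries oxygen) should give allenylphenol 5, which closes to the 2,2-dimethylchromene by 1,5-hydrogen shift and 6π-electrocyclisation, the standard thermal chromene synthesis from aryl 1,1-dimethylpropargyl ethers.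

Step 4
Reactants: 6 5-bromo-8-(methoxymethoxy)-2,2-dimethyl-2H-chromene-6-carbaldehyde; 7 tributyl(3-methylbut-2-en-1-yl)stannane
Product: 8 8-(methoxymethoxy)-2,2-dimethyl-5-(3-methylbut-2-en-1-yl)-2H-chromene-6-carbaldehyde
Conditions: Pd(PPh3)4 (5 mol %), DMF, 95 °C
Reagents that add atoms: none
Why: Stille coupling, in which zerovalent palladium inserts into the C–Br bond activated by the ortho formyl group and the allylpalladium intermediate should reductively eliminate at its unsubstituted terminus, the di-ortho-substituted aryl group favouring the linear prenyl isomer.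

Step 5
Reactants: 8 8-(methoxymethoxy)-2,2-dimethyl-5-(3-methylbut-2-en-1-yl)-2H-chromene-6-carbaldehyde; 9 tributyl[(methoxymethoxy)methyl]stannane
Product: 11 racemic 2-(methoxymethoxy)-1-ArB-ethan-1-ol, via (methoxymethoxy)methyllithium 10 (not isolated)
Conditions: 9, n-BuLi, THF, −78 °C; then 8, −78 °C; aq NH4Cl
Reagents that add atoms: none
Why: Tin–lithium exchange should give the α-alkoxymethyllithium 10, which adds 1,2 to the aldehyde; the carbinol centre forms without control as a racemate and is removed in the next step.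

Step 6
Reactants: 11 racemic 2-(methoxymethoxy)-1-ArB-ethan-1-ol
Product: 12 2-(methoxymethoxy)-1-ArB-ethan-1-one
Conditions: Dess–Martin periodinane, pyridine, CH2Cl2, 0 °C → rt
Reagents that add atoms: none
Why: Dess–Martin oxidation of a secondary benzylic alcohol to the aryl ketone is mild enough for the MOM ethers, the chromene and the prenyl alkene, with pyridine buffering the acid released.

Step 7
Reactants: 12 2-(methoxymethoxy)-1-ArB-ethan-1-one; 13 2,4,6-trifluorobenzoyl chloride
Product: 14 racemic 2-(methoxymethoxy)-1-ArB-3-(2,4,6-trifluorophenyl)propane-1,3-dione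
Conditions: LiN(SiMe3)2 (2.2 equiv), THF, −78 °C; then 13, −78 → −20 °C; aq NH4Cl
Reagents that add atoms: none
Why: Claisen-type C-acylation of a ketone lithium enolate with an aroyl chloride, in which the second equivalent of base deprotonates the much more acidic 1,3-diketone as it forms and so shields it from further acylation.

Step 8
Reactants: 14 racemic 2-(methoxymethoxy)-1-ArB-3-(2,4,6-trifluorophenyl)propane-1,3-dione
Product: 15 5,7-difluoro-3-(methoxymethoxy)-2-ArB-4H-chromen-4-one
Conditions: K2CO3, DMF, rt → 50 °C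
Reagents that add atoms: none
Why: K2CO3 removes the acidic C2 proton between the two carbonyls, and the enolate oxygen on the ring B carbonyl adds to a fluorine-bearing carbon ortho to the aroyl carbonyl to give a Meisenheimer-type anion, stabilised by that carbonyl and by the two other fluorines, which then loses fluoride (intramolecular SNAr, addition–elimination). The closest known reaction is the base-mediated cyclisation of 1-(2-fluoroaryl)-1,3-diketones to chromones and flavones. Ring C closes by O1–C8a bond formation through a six-membered transition state, 6-exo with respect to the C–F bond that breaks and 6-endo-trig when viewed as conjugate addition to the C8a=C4a–C4=O unit. No stereocentre is created, and the racemic C2 centre of 14 becomes sp2. The step needs attack by oxygen and not by carbon and a single site of attack: attack through the central carbon or through the other enolate oxygen would need a four-membered ring, the two ortho fluorines are interchanged by rotation about the aryl–carbonyl bond so only one chromone can result, the para fluorine is out of reach, and ring B offers no leaving group.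

Step 9
Reactants: 15 5,7-difluoro-3-(methoxymethoxy)-2-ArB-4H-chromen-4-one; 16 3-methylbut-2-en-1-ol
Product: 17 5-fluoro-3-(methoxymethoxy)-2-ArB-7-[(3-methylbut-2-en-1-yl)oxy]-4H-chromen-4-one
Conditions: 16, KN(SiMe3)2 (1.05 equiv), 18-crown-6, THF–DMF, −40 → 0 °C
Reagents that add atoms: none
Why: Intermolecular SNAr of an alkoxide on a fluorochromone, in which the unhindered C7 fluorine para to C4a should react first because a crown-separated potassium alkoxide in a polar medium is not steered to the peri C5 fluorine by chelation to the carbonyl, and one equivalent at low temperature should stop at monosubstitution.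

Step 10
Reactants: 17 5-fluoro-3-(methoxymethoxy)-2-ArB-7-[(3-methylbut-2-en-1-yl)oxy]-4H-chromen-4-one
Product: 20 3-(methoxymethoxy)-2-ArB-7-[(3-methylbut-2-en-1-yl)oxy]-4-oxo-4H-chromen-5-yl acetate, via 5-[2-(methylsulfonyl)ethoxy]flavone 18 (not isolated), via 5-hydroxyflavone 19 (not isolated)
Conditions: MeSO2CH2CH2OH, NaH, DMF, 0 °C → rt; then Ac2O, 0 °C → rt
Reagents that add atoms: 2-(methylsulfonyl)ethanol, CS(=O)(=O)CCO; acetic anhydride, CC(=O)OC(C)=O
Why: The sodium alkoxide of 2-(methylsulfonyl)ethanol, helped by sodium bridging to the C4 carbonyl, should displace the ortho C5 fluorine by SNAr, excess base then expels methyl vinyl sulfone by E1cB elimination to unmask the phenoxide of 19 (an established hydroxide-surrogate protocol), and acetic anhydride acylates that phenoxide in the same flask.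

Step 11
Reactants: 20 3-(methoxymethoxy)-2-ArB-7-[(3-methylbut-2-en-1-yl)oxy]-4-oxo-4H-chromen-5-yl acetate
Product: 21 7-hydroxy-3-(methoxymethoxy)-2-ArB-8-(2-methylbut-3-en-2-yl)-4-oxo-4H-chromen-5-yl acetate
Conditions: PhNEt2, 190 °C, argon
Reagents that add atoms: none
Why: Aromatic Claisen rearrangement (a [3,3]-sigmatropic shift of the aryl prenyl ether followed by tautomerisation) inverts the allyl unit to the 1,1-dimethylallyl group, and with the C5 oxygen acetylated (no hydrogen bond to the C4 carbonyl, less electron density at C6) the shift is expected at C8, the usual site for 7-allyloxychromones that lack a chelated 5-hydroxyl.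

Step 12
Reactants: 21 7-hydroxy-3-(methoxymethoxy)-2-ArB-8-(2-methylbut-3-en-2-yl)-4-oxo-4H-chromen-5-yl acetate
Product: 23 broussoflavonol D, via deacetylated bis-MOM ether 22 (not isolated)
Conditions: K2CO3, MeOH, rt; then 3 M aq HCl, 45 °C
Reagents that add atoms: none
Why: Base-mediated methanolysis should remove the aryl acetate while the 3-oxygen is still protected (so no air-sensitive flavonol anion forms), and acidification then cleaves both MOM acetals (acetal hydrolysis) under conditions mild enough for the prenyl, 1,1-dimethylallyl and chromene alkenes.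

Compound list
1 | 2-bromo-4,5-dihydroxybenzaldehyde | O=Cc1cc(O)c(O)cc1Br | starting material
2 | 3-chloro-3-methylbut-1-yne | C#CC(C)(C)Cl | starting material
3 | 2-bromo-5-hydroxy-4-[(2-methylbut-3-yn-2-yl)oxy]benzaldehyde | O=Cc1cc(O)c(OC(C)(C)C#C)cc1Br | intermediate
4 | 2-bromo-5-(methoxymethoxy)-4-[(2-methylbut-3-yn-2-yl)oxy]benzaldehyde | O=Cc1cc(OCOC)c(OC(C)(C)C#C)cc1Br | intermediate
5 | 2-bromo-4-hydroxy-5-(methoxymethoxy)-3-(3-methylbuta-1,2-dien-1-yl)benzaldehyde | O=Cc1cc(OCOC)c(O)c(C=C=C(C)C)c1Br | intermediate (not isolated)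
6 | 5-bromo-8-(methoxymethoxy)-2,2-dimethyl-2H-chromene-6-carbaldehyde | O=Cc1cc(OCOC)c2c(c1Br)C=CC(C)(C)O2 | intermediate
7 | tributyl(3-methylbut-2-en-1-yl)stannane | CCCC[Sn](CCCC)(CCCC)CC=C(C)C | starting material
8 | 8-(methoxymethoxy)-2,2-dimethyl-5-(3-methylbut-2-en-1-yl)-2H-chromene-6-carbaldehyde | O=Cc1cc(OCOC)c2c(c1CC=C(C)C)C=CC(C)(C)O2 | intermediate
9 | tributyl[(methoxymethoxy)methyl]stannane | CCCC[Sn](CCCC)(CCCC)COCOC | starting material
10 | (methoxymethoxy)methyllithium | [Li]COCOC | intermediate (not isolated)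
11 | racemic 2-(methoxymethoxy)-1-[8-(methoxymethoxy)-2,2-dimethyl-5-(3-methylbut-2-en-1-yl)-2H-chromen-6-yl]ethan-1-ol | OC(COCOC)c1cc(OCOC)c2c(c1CC=C(C)C)C=CC(C)(C)O2 | intermediate
12 | 2-(methoxymethoxy)-1-[8-(methoxymethoxy)-2,2-dimethyl-5-(3-methylbut-2-en-1-yl)-2H-chromen-6-yl]ethan-1-one | O=C(COCOC)c1cc(OCOC)c2c(c1CC=C(C)C)C=CC(C)(C)O2 | intermediate
13 | 2,4,6-trifluorobenzoyl chloride | O=C(Cl)c1c(F)cc(F)cc1F | starting material
14 | racemic 2-(methoxymethoxy)-1-[8-(methoxymethoxy)-2,2-dimethyl-5-(3-methylbut-2-en-1-yl)-2H-chromen-6-yl]-3-(2,4,6-trifluorophenyl)propane-1,3-dione | O=C(c1c(F)cc(F)cc1F)C(OCOC)C(=O)c1cc(OCOC)c2c(c1CC=C(C)C)C=CC(C)(C)O2 | intermediate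
15 | 5,7-difluoro-3-(methoxymethoxy)-2-[8-(methoxymethoxy)-2,2-dimethyl-5-(3-methylbut-2-en-1-yl)-2H-chromen-6-yl]-4H-chromen-4-one | Fc1cc(F)c2c(c1)oc(-c1cc(OCOC)c3c(c1CC=C(C)C)C=CC(C)(C)O3)c(OCOC)c2=O | intermediate
16 | 3-methylbut-2-en-1-ol | CC(C)=CCO | starting material
17 | 5-fluoro-3-(methoxymethoxy)-2-[8-(methoxymethoxy)-2,2-dimethyl-5-(3-methylbut-2-en-1-yl)-2H-chromen-6-yl]-7-[(3-methylbut-2-en-1-yl)oxy]-4H-chromen-4-one | CC(C)=CCOc1cc(F)c2c(c1)oc(-c1cc(OCOC)c3c(c1CC=C(C)C)C=CC(C)(C)O3)c(OCOC)c2=O | intermediate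
18 | 3-(methoxymethoxy)-2-[8-(methoxymethoxy)-2,2-dimethyl-5-(3-methylbut-2-en-1-yl)-2H-chromen-6-yl]-7-[(3-methylbut-2-en-1-yl)oxy]-5-[2-(methylsulfonyl)ethoxy]-4H-chromen-4-one | CC(C)=CCOc1cc(OCCS(C)(=O)=O)c2c(c1)oc(-c1cc(OCOC)c3c(c1CC=C(C)C)C=CC(C)(C)O3)c(OCOC)c2=O | intermediate (not isolated)
19 | 5-hydroxy-3-(methoxymethoxy)-2-[8-(methoxymethoxy)-2,2-dimethyl-5-(3-methylbut-2-en-1-yl)-2H-chromen-6-yl]-7-[(3-methylbut-2-en-1-yl)oxy]-4H-chromen-4-one | CC(C)=CCOc1cc(O)c2c(c1)oc(-c1cc(OCOC)c3c(c1CC=C(C)C)C=CC(C)(C)O3)c(OCOC)c2=O | intermediate (not isolated)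
20 | 3-(methoxymethoxy)-2-[8-(methoxymethoxy)-2,2-dimethyl-5-(3-methylbut-2-en-1-yl)-2H-chromen-6-yl]-7-[(3-methylbut-2-en-1-yl)oxy]-4-oxo-4H-chromen-5-yl acetate | CC(C)=CCOc1cc(OC(C)=O)c2c(c1)oc(-c1cc(OCOC)c3c(c1CC=C(C)C)C=CC(C)(C)O3)c(OCOC)c2=O | intermediate
21 | 7-hydroxy-3-(methoxymethoxy)-2-[8-(methoxymethoxy)-2,2-dimethyl-5-(3-methylbut-2-en-1-yl)-2H-chromen-6-yl]-8-(2-methylbut-3-en-2-yl)-4-oxo-4H-chromen-5-yl acetate | C=CC(C)(C)c1c(O)cc(OC(C)=O)c2c(=O)c(OCOC)c(-c3cc(OCOC)c4c(c3CC=C(C)C)C=CC(C)(C)O4)oc12 | intermediate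
22 | 5,7-dihydroxy-3-(methoxymethoxy)-2-[8-(methoxymethoxy)-2,2-dimethyl-5-(3-methylbut-2-en-1-yl)-2H-chromen-6-yl]-8-(2-methylbut-3-en-2-yl)-4H-chromen-4-one | C=CC(C)(C)c1c(O)cc(O)c2c(=O)c(OCOC)c(-c3cc(OCOC)c4c(c3CC=C(C)C)C=CC(C)(C)O4)oc12 | intermediate (not isolated)
23 | broussoflavonol D, 3,5,7-trihydroxy-2-[8-hydroxy-2,2-dimethyl-5-(3-methylbut-2-en-1-yl)-2H-chromen-6-yl]-8-(2-methylbut-3-en-2-yl)-4H-chromen-4-one (no stereocentre) | C=CC(C)(C)c1c(O)cc(O)c2c(=O)c(O)c(-c3cc(O)c4c(c3CC=C(C)C)C=CC(C)(C)O4)oc12 | target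

Total step count: 12. Longest linear sequence: 12 steps (1 → 23); every other component is purchased.

Steps most likely to fail

Step 11. The allyl unit may migrate to C6 as well as C8, above all if the acetyl group is passed between phenols at 190 °C and a hydrogen-bonded 5-hydroxyl is restored; prolonged heating may also close the new phenol onto its alkene. The fallback replaces the ester by an ether that cannot migrate. It sets out from 19, isolated by quenching step 10 with aqueous NH4Cl in place of Ac2O. NaH and MOMCl in DMF at 0 °C should convert it into the 5-(methoxymethoxy)-7-prenyloxy tris-MOM flavone F4. Heating in PhNEt2 at 190 °C should then give the 7-hydroxy-8-(2-methylbut-3-en-2-yl) tris-MOM flavone F5 by the same Claisen shift. Treatment with 3 M aq HCl in MeOH at 45 °C removes all three acetals and rejoins the route at 23.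

Step 9. The alkoxide may attack the peri C5 fluorine in competition with C7, or substitute twice. The fallback gives up site selection and sets out from 15. Excess sodium allyl oxide (allyl alcohol, NaH, DMF, rt → 60 °C) should displace both fluorides to give the 5,7-bis(allyloxy)flavone F2. Pd(PPh3)4 and morpholine in THF then remove both allyl groups to give the 5,7-dihydroxyflavone F3. Prenyl bromide and K2CO3 in acetone alkylate only the free 7-hydroxyl, the hydrogen-bonded 5-hydroxyl staying inert, which rejoins the route at 19; acetylation (Ac2O, pyridine, DMAP) then gives 20.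

Step 7. The enolate may be acylated on oxygen in competition with carbon, or the amide base may consume the acid chloride. The fallback forms the same C–C bond by aldol addition, which can only occur at carbon, and sets out from 12. Its lithium enolate (LiN(SiMe3)2, THF, −78 °C) is added to purchased 2,4,6-trifluorobenzaldehyde to give the β-hydroxy ketone 3-hydroxy-2-(methoxymethoxy)-1-ArB-3-(2,4,6-trifluorophenyl)propan-1-one F1 as a mixture of racemic diastereomers. Oxidation with Dess–Martin periodinane (pyridine, CH2Cl2) should then deliver the diketone and rejoin the route at 14.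

Further compounds
F1 | step 7 | 3-hydroxy-2-(methoxymethoxy)-1-[8-(methoxymethoxy)-2,2-dimethyl-5-(3-methylbut-2-en-1-yl)-2H-chromen-6-yl]-3-(2,4,6-trifluorophenyl)propan-1-one (mixture of racemic diastereomers) | OC(c1c(F)cc(F)cc1F)C(OCOC)C(=O)c1cc(OCOC)c2c(c1CC=C(C)C)C=CC(C)(C)O2
F2 | step 9 | 5,7-bis(allyloxy)-3-(methoxymethoxy)-2-[8-(methoxymethoxy)-2,2-dimethyl-5-(3-methylbut-2-en-1-yl)-2H-chromen-6-yl]-4H-chromen-4-one | C=CCOc1cc(OCC=C)c2c(c1)oc(-c1cc(OCOC)c3c(c1CC=C(C)C)C=CC(C)(C)O3)c(OCOC)c2=O
F3 | step 9 | 5,7-dihydroxy-3-(methoxymethoxy)-2-[8-(methoxymethoxy)-2,2-dimethyl-5-(3-methylbut-2-en-1-yl)-2H-chromen-6-yl]-4H-chromen-4-one | Oc1cc(O)c2c(c1)oc(-c1cc(OCOC)c3c(c1CC=C(C)C)C=CC(C)(C)O3)c(OCOC)c2=O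
F4 | step 11 | 3,5-bis(methoxymethoxy)-2-[8-(methoxymethoxy)-2,2-dimethyl-5-(3-methylbut-2-en-1-yl)-2H-chromen-6-yl]-7-[(3-methylbut-2-en-1-yl)oxy]-4H-chromen-4-one | CC(C)=CCOc1cc(OCOC)c2c(c1)oc(-c1cc(OCOC)c3c(c1CC=C(C)C)C=CC(C)(C)O3)c(OCOC)c2=O
F5 | step 11 | 7-hydroxy-3,5-bis(methoxymethoxy)-2-[8-(methoxymethoxy)-2,2-dimethyl-5-(3-methylbut-2-en-1-yl)-2H-chromen-6-yl]-8-(2-methylbut-3-en-2-yl)-4H-chromen-4-one | C=CC(C)(C)c1c(O)cc(OCOC)c2c(=O)c(OCOC)c(-c3cc(OCOC)c4c(c3CC=C(C)C)C=CC(C)(C)O4)oc12
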